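## Retrosynthetic overview
1. Target 23 comes from penta-O-benzyl (S)-flavanone 22 by global hydrogenolysis. 22 comes from racemic 21, with C-2 secured by a Ru-catalysed transfer-hydrogenation kinetic resolution.
2. Flavanone ring C (O1–C2) comes from oxa-Michael closure of 2'-hydroxychalcone 20. The Cα=Cβ bond of 20 comes from a Claisen–Schmidt aldol condensation of acetophenone 18 with flavonyl-benzaldehyde 15, which is the key fragment union.
3. 15 comes from Suzuki coupling of 6-iodoflavone 11 with formylaryl boronate 14 (the 3'–6'' biaryl bond).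
4. 11 comes from tri-O-benzylapigenin 7, made by a first Claisen–Schmidt condensation (2 + 3) and I2/DMSO closure. Both 2 and 18 derive from phloroacetophenone 1.
5. Ring order: flavone pyranone (step 3), then the biaryl bond (step 9), then the flavanone pyranone (step 13).

Assumption: the 3'–6'' biaryl axis (three ortho oxygen substituents) rotates freely on the laboratory time scale, so C-2 is the only stereogenic element to control, as in the given SMILES.

## Route

Step 1
Reactants: 1 2,4,6-trihydroxyacetophenone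
Product: 2 1-[2,4-bis(benzyloxy)-6-hydroxyphenyl]ethan-1-one
Conditions: BnBr (2.1 equiv), K2CO3 (2.2 equiv), DMF, rt to 50 °C
Reagents that add atoms: benzyl bromide, BrCc1ccccc1
Why: Williamson ether synthesis in which two phenols are capped and the last OH, locked in a hydrogen bond to the acetyl C=O, stays free.

Step 2
Reactants: 2 1-[2,4-bis(benzyloxy)-6-hydroxyphenyl]ethan-1-one; 3 4-(benzyloxy)benzaldehyde
Product: 5 (E)-1-[2,4-bis(benzyloxy)-6-hydroxyphenyl]-3-[4-(benzyloxy)phenyl]prop-2-en-1-one, via aldol adduct 4 (not isolated)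
Conditions: KOH (50% aq), EtOH, rt, 48 h; then 1 M HCl
Reagents that add atoms: none
Why: Claisen–Schmidt aldol condensation in which the ketone enolate adds to the non-enolisable aldehyde and aldol 4 loses water by E1cB to give the conjugated (E)-enone.

Step 3
Reactants: 5 (E)-1-[2,4-bis(benzyloxy)-6-hydroxyphenyl]-3-[4-(benzyloxy)phenyl]prop-2-en-1-one
Product: 7 5,7-bis(benzyloxy)-2-[4-(benzyloxy)phenyl]-4H-chromen-4-one, via flavanone 6 (not isolated)
Conditions: I2 (10 mol%), DMSO, 130 °C, 3 h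
Reagents that add atoms: none
Why: Iodine/DMSO oxidative cyclisation in which the 2'-hydroxychalcone closes by oxa-Michael addition to flavanone 6, catalytic iodine dehydrogenates it with DMSO as terminal oxidant, and any 5-O-debenzylated material is simply the product of step 4.

Step 4
Reactants: 7 5,7-bis(benzyloxy)-2-[4-(benzyloxy)phenyl]-4H-chromen-4-one
Product: 9 7-(benzyloxy)-2-[4-(benzyloxy)phenyl]-5-hydroxy-4H-chromen-4-one, via dichloroboryl ether 8 (not isolated)
Conditions: BCl3 (1.1 equiv), CH2Cl2, −78 °C, 1 h; then H2O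
Reagents that add atoms: none
Why: Chelation-directed Lewis-acid ether cleavage in which BCl3 sits between the C-4 carbonyl and the peri 5-oxygen, so only that benzyl group leaves as benzyl chloride and chelate 8 is hydrolysed on work-up.

Step 5
Reactants: 9 7-(benzyloxy)-2-[4-(benzyloxy)phenyl]-5-hydroxy-4H-chromen-4-one
Product: 10 7-(benzyloxy)-2-[4-(benzyloxy)phenyl]-5-hydroxy-6-iodo-4H-chromen-4-one
Conditions: BnNMe3ICl2 (1.05 equiv), CaCO3 (2 equiv), CH2Cl2/MeOH 5:2, rt, 16 h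
Reagents that add atoms: benzyltrimethylammonium dichloroiodate, C[N+](C)(C)Cc1ccccc1.Cl[I-]Cl
Why: Electrophilic aromatic iodination that, with the 5-OH free, takes 5,7-dioxygenated flavones at C-6 (ortho to the free phenol) rather than C-8, and this is checked by the HMBC cross-peak from the chelated 5-OH to the iodinated carbon.

Step 6
Reactants: 10 7-(benzyloxy)-2-[4-(benzyloxy)phenyl]-5-hydroxy-6-iodo-4H-chromen-4-one
Product: 11 5,7-bis(benzyloxy)-2-[4-(benzyloxy)phenyl]-6-iodo-4H-chromen-4-one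
Conditions: BnBr (1.5 equiv), K2CO3 (3 equiv), DMF, 70 °C
Reagents that add atoms: benzyl bromide, BrCc1ccccc1
Why: Williamson ether synthesis in warm DMF that overcomes the 5-OH hydrogen bond, removes the acidic chelating phenol before cross-coupling, and keeps benzyl as the only phenol protecting group.

Step 7
Reactants: 12 3-bromo-4-hydroxybenzaldehyde
Product: 13 4-(benzyloxy)-3-bromobenzaldehyde
Conditions: BnBr (1.1 equiv), K2CO3 (1.5 equiv), DMF, rt
Reagents that add atoms: benzyl bromide, BrCc1ccccc1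
Why: Williamson ether synthesis of an acidic para-formyl phenol, which is clean and high yielding.

Step 8
Reactants: 13 4-(benzyloxy)-3-bromobenzaldehyde
Product: 14 4-(benzyloxy)-3-(4,4,5,5-tetramethyl-1,3,2-dioxaborolan-2-yl)benzaldehyde
Conditions: B2pin2 (1.2 equiv), PdCl2(dppf) (3 mol%), KOAc (3 equiv), 1,4-dioxane, 90 °C
Reagents that add atoms: bis(pinacolato)diboron, CC1(C)OB(OC1(C)C)B1OC(C)(C)C(C)(C)O1
Why: Miyaura borylation, whose weak acetate base tolerates the aldehyde and suppresses homocoupling.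

Step 9
Reactants: 11 5,7-bis(benzyloxy)-2-[4-(benzyloxy)phenyl]-6-iodo-4H-chromen-4-one; 14 4-(benzyloxy)-3-(4,4,5,5-tetramethyl-1,3,2-dioxaborolan-2-yl)benzaldehyde
Product: 15 4-(benzyloxy)-3-{5,7-bis(benzyloxy)-2-[4-(benzyloxy)phenyl]-4-oxo-4H-chromen-6-yl}benzaldehyde
Conditions: Pd(OAc)2 (5 mol%), SPhos (2-dicyclohexylphosphino-2',6'-dimethoxybiphenyl, 10 mol%), K3PO4 (3 equiv), toluene/H2O 10:1, 90 °C
Reagents that add atoms: none
Why: Suzuki–Miyaura coupling in which the bulky electron-rich biarylphosphine on zerovalent palladium handles the doubly ortho-substituted iodide, and neither the flavone nor the non-enolisable aldehyde is touched by aqueous phosphate.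

Step 10
Reactants: 2 1-[2,4-bis(benzyloxy)-6-hydroxyphenyl]ethan-1-one
Product: 16 1-[2,4-bis(benzyloxy)-6-methoxyphenyl]ethan-1-one
Conditions: MeI (2 equiv), K2CO3 (2 equiv), DMF, 40 °C
Reagents that add atoms: iodomethane, CI
Why: Williamson O-methylation of the only free phenol, which places the methyl ether unambiguously at the future C-5 of the flavanone.

Step 11
Reactants: 16 1-[2,4-bis(benzyloxy)-6-methoxyphenyl]ethan-1-one
Product: 18 1-[4-(benzyloxy)-2-hydroxy-6-methoxyphenyl]ethan-1-one, via dichloroboryl ether 17 (not isolated)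
Conditions: BCl3 (1.05 equiv), CH2Cl2, −78 °C, 45 min; then H2O
Reagents that add atoms: none
Why: Chelation-directed Lewis-acid ether cleavage that activates only the ethers ortho to the acetyl group, and of these the benzyl ether is cleaved far faster than the methyl ether at −78 °C, so the para benzyl and the OMe survive.

Step 12 (key step)
Reactants: 15 4-(benzyloxy)-3-{5,7-bis(benzyloxy)-2-[4-(benzyloxy)phenyl]-4-oxo-4H-chromen-6-yl}benzaldehyde; 18 1-[4-(benzyloxy)-2-hydroxy-6-methoxyphenyl]ethan-1-one (1.3 equiv)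
Product: 20 5,7-bis(benzyloxy)-6-{2-(benzyloxy)-5-[(E)-3-(4-(benzyloxy)-2-hydroxy-6-methoxyphenyl)-3-oxoprop-1-en-1-yl]phenyl}-2-[4-(benzyloxy)phenyl]-4H-chromen-4-one, via aldol adduct 19 (not isolated)
Conditions: KOH (50% aq, 15 equiv), EtOH/THF 1:1, rt, 48–72 h; then 1 M HCl to pH 5, 0 °C
Reagents that add atoms: none
Why: Claisen–Schmidt aldol condensation, standard for 2'-hydroxy-4',6'-dialkoxyacetophenones, in which the enolate of 18 attacks the only aldehyde present and E1cB dehydration of 19 gives the (E)-chalcone, while the flavone, a donor-rich vinylogous ester without acidic C–H, stays a spectator at rt.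

Step 13
Reactants: 20 the (E)-2'-hydroxychalcone of step 12
Product: 21 rac-5,7-bis(benzyloxy)-6-{2-(benzyloxy)-5-[7-(benzyloxy)-5-methoxy-4-oxochroman-2-yl]phenyl}-2-[4-(benzyloxy)phenyl]-4H-chromen-4-one
Conditions: NaOAc (10 equiv), EtOH/THF 3:1, reflux, 36 h; recovered 20 is resubmitted
Reagents that add atoms: none
Why: Intramolecular oxa-Michael addition (chalcone–flavanone isomerisation), favoured because the 6'-methoxy group twists the chalcone carbonyl out of conjugation, which forms C-2 as a racemate to be resolved in step 14.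

Step 14
Reactants: 21 racemic penta-O-benzyl flavanone–flavone
Product: 22 5,7-bis(benzyloxy)-6-{2-(benzyloxy)-5-[(2S)-7-(benzyloxy)-5-methoxy-4-oxochroman-2-yl]phenyl}-2-[4-(benzyloxy)phenyl]-4H-chromen-4-one
Conditions: RuCl[(R,R)-TsDPEN](p-cymene) (2 mol%; TsDPEN = N-tosyl-1,2-diphenylethylenediamine), HCO2H/Et3N 5:2, EtOAc, 40 °C, stopped at 52–55% conversion (chiral HPLC); chromatography
Reagents that add atoms: none
Why: Kinetic resolution by Noyori asymmetric transfer hydrogenation, in which the (R,R)-catalyst delivers hydride to give a 4R carbinol and does so fast only on the face anti to the 2-aryl group, so the (2R)-ketone becomes the (2R,4R)-cis-flavan-4-ol while the mismatched (2S)-ketone 22 is recovered in ≥98% ee without epimerisation in the acidic medium.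

Step 15
Reactants: 22 (2S)-penta-O-benzyl flavanone–flavone
Product: 23 6-{2-hydroxy-5-[(2S)-7-hydroxy-5-methoxy-4-oxo-3,4-dihydro-2H-chromen-2-yl]phenyl}-5,7-dihydroxy-2-(4-hydroxyphenyl)-4H-chromen-4-one
Conditions: H2 (1 atm), 10% Pd/C, THF/MeOH 1:1, rt; filtration, Sephadex LH-20 (MeOH)
Reagents that add atoms: none
Why: Catalytic hydrogenolysis removes all five benzyl ethers under neutral conditions that leave the aryl methyl ether, the flavone C2=C3 bond and both carbonyls intact and give no base-induced ring opening, so the 2S centre is retained.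

## Compound list
1 | 2,4,6-trihydroxyacetophenone (phloroacetophenone) | CC(=O)c1c(O)cc(O)cc1O | starting material
2 | 1-[2,4-bis(benzyloxy)-6-hydroxyphenyl]ethan-1-one | CC(=O)c1c(O)cc(OCc2ccccc2)cc1OCc1ccccc1 | intermediate
3 | 4-(benzyloxy)benzaldehyde | O=Cc1ccc(OCc2ccccc2)cc1 | starting material
4 | rac-1-[2,4-bis(benzyloxy)-6-hydroxyphenyl]-3-[4-(benzyloxy)phenyl]-3-hydroxypropan-1-one (not isolated) | O=C(CC(O)c1ccc(OCc2ccccc2)cc1)c1c(O)cc(OCc2ccccc2)cc1OCc1ccccc1 | intermediate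
5 | (E)-1-[2,4-bis(benzyloxy)-6-hydroxyphenyl]-3-[4-(benzyloxy)phenyl]prop-2-en-1-one | O=C(/C=C/c1ccc(OCc2ccccc2)cc1)c1c(O)cc(OCc2ccccc2)cc1OCc1ccccc1 | intermediate
6 | rac-5,7-bis(benzyloxy)-2-[4-(benzyloxy)phenyl]chroman-4-one (not isolated) | O=C1CC(c2ccc(OCc3ccccc3)cc2)Oc2cc(OCc3ccccc3)cc(OCc3ccccc3)c12 | intermediate
7 | 5,7-bis(benzyloxy)-2-[4-(benzyloxy)phenyl]-4H-chromen-4-one | O=c1cc(-c2ccc(OCc3ccccc3)cc2)oc2cc(OCc3ccccc3)cc(OCc3ccccc3)c12 | intermediate
8 | 7-(benzyloxy)-2-[4-(benzyloxy)phenyl]-5-[(dichloroboranyl)oxy]-4H-chromen-4-one (not isolated) | O=c1cc(-c2ccc(OCc3ccccc3)cc2)oc2cc(OCc3ccccc3)cc(OB(Cl)Cl)c12 | intermediate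
9 | 7-(benzyloxy)-2-[4-(benzyloxy)phenyl]-5-hydroxy-4H-chromen-4-one | O=c1cc(-c2ccc(OCc3ccccc3)cc2)oc2cc(OCc3ccccc3)cc(O)c12 | intermediate
10 | 7-(benzyloxy)-2-[4-(benzyloxy)phenyl]-5-hydroxy-6-iodo-4H-chromen-4-one | O=c1cc(-c2ccc(OCc3ccccc3)cc2)oc2cc(OCc3ccccc3)c(I)c(O)c12 | intermediate
11 | 5,7-bis(benzyloxy)-2-[4-(benzyloxy)phenyl]-6-iodo-4H-chromen-4-one | O=c1cc(-c2ccc(OCc3ccccc3)cc2)oc2cc(OCc3ccccc3)c(I)c(OCc3ccccc3)c12 | intermediate
12 | 3-bromo-4-hydroxybenzaldehyde | O=Cc1ccc(O)c(Br)c1 | starting material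
13 | 4-(benzyloxy)-3-bromobenzaldehyde | O=Cc1ccc(OCc2ccccc2)c(Br)c1 | intermediate
14 | 4-(benzyloxy)-3-(4,4,5,5-tetramethyl-1,3,2-dioxaborolan-2-yl)benzaldehyde | O=Cc1ccc(OCc2ccccc2)c(B2OC(C)(C)C(C)(C)O2)c1 | intermediate
15 | 4-(benzyloxy)-3-{5,7-bis(benzyloxy)-2-[4-(benzyloxy)phenyl]-4-oxo-4H-chromen-6-yl}benzaldehyde | O=Cc1ccc(OCc2ccccc2)c(-c2c(OCc3ccccc3)cc3oc(-c4ccc(OCc5ccccc5)cc4)cc(=O)c3c2OCc2ccccc2)c1 | intermediate
16 | 1-[2,4-bis(benzyloxy)-6-methoxyphenyl]ethan-1-one | CC(=O)c1c(OC)cc(OCc2ccccc2)cc1OCc1ccccc1 | intermediate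
17 | 1-{4-(benzyloxy)-2-[(dichloroboranyl)oxy]-6-methoxyphenyl}ethan-1-one (not isolated) | CC(=O)c1c(OB(Cl)Cl)cc(OCc2ccccc2)cc1OC | intermediate
18 | 1-[4-(benzyloxy)-2-hydroxy-6-methoxyphenyl]ethan-1-one | CC(=O)c1c(O)cc(OCc2ccccc2)cc1OC | intermediate
19 | racemic β-hydroxy ketone from 15 and 18 (not isolated) | COc1cc(OCc2ccccc2)cc(O)c1C(=O)CC(O)c1ccc(OCc2ccccc2)c(-c2c(OCc3ccccc3)cc3oc(-c4ccc(OCc5ccccc5)cc4)cc(=O)c3c2OCc2ccccc2)c1 | intermediate
20 | (E)-2'-hydroxychalcone–flavone, penta-O-benzyl | COc1cc(OCc2ccccc2)cc(O)c1C(=O)/C=C/c1ccc(OCc2ccccc2)c(-c2c(OCc3ccccc3)cc3oc(-c4ccc(OCc5ccccc5)cc4)cc(=O)c3c2OCc2ccccc2)c1 | intermediate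
21 | racemic penta-O-benzyl flavanone–flavone | COc1cc(OCc2ccccc2)cc2c1C(=O)CC(c1ccc(OCc3ccccc3)c(-c3c(OCc4ccccc4)cc4oc(-c5ccc(OCc6ccccc6)cc5)cc(=O)c4c3OCc3ccccc3)c1)O2 | intermediate
22 | (2S)-penta-O-benzyl flavanone–flavone | COc1cc(OCc2ccccc2)cc2c1C(=O)C[C@@H](c1ccc(OCc3ccccc3)c(-c3c(OCc4ccccc4)cc4oc(-c5ccc(OCc6ccccc6)cc5)cc(=O)c4c3OCc3ccccc3)c1)O2 | intermediate
23 | (2S)-2,3-dihydrorobustaflavone 5-methyl ether (CNP0332590.1) | COc1cc(O)cc2c1C(=O)C[C@@H](c1ccc(O)c(-c3c(O)cc4oc(-c5ccc(O)cc5)cc(=O)c4c3O)c1)O2 | target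

## Step count and risks
Total steps: 15.
Longest linear sequence: 11 steps (1, 2, 3, 4, 5, 6, 9, 12, 13, 14, 15).

**Step 9 (tri-ortho-substituted biaryl).** Protodeboronation of 14 and hydrodeiodination of 11 can outrun a slow transmetalation.
- The fallback changes the nucleophile from boron to zinc and masks the aldehyde. It sets out from 13 and 11 and comes back at 15.
- Aldehyde 13 is acetalised (ethylene glycol, TsOH, toluene, Dean–Stark) to 2-[4-(benzyloxy)-3-bromophenyl]-1,3-dioxolane F1.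
- Br/Li exchange (n-BuLi, THF, −78 °C) gives [2-(benzyloxy)-5-(1,3-dioxolan-2-yl)phenyl]lithium F2.
- ZnCl2 converts this into [2-(benzyloxy)-5-(1,3-dioxolan-2-yl)phenyl]zinc chloride F3.
- Negishi coupling with 11 (Pd2(dba)3, SPhos, THF, 60 °C) gives 5,7-bis(benzyloxy)-6-[2-(benzyloxy)-5-(1,3-dioxolan-2-yl)phenyl]-2-[4-(benzyloxy)phenyl]-4H-chromen-4-one F4.
- 1 M HCl/THF hydrolyses F4 to 15.

**Step 12 (late aldol condensation next to a flavone).** Long exposure to KOH may open the pyranone ring, and the poor solubility of 15 may stall the reaction.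
- The fallback reverses the order of the two fragment unions, so that the aldol runs before any flavone is present. It sets out from 13, 18 and 11 and comes back at 20.
- Ketone 18 and aldehyde 13 are condensed (KOH, EtOH, rt) through the transient 1-[4-(benzyloxy)-2-hydroxy-6-methoxyphenyl]-3-[4-(benzyloxy)-3-bromophenyl]-3-hydroxypropan-1-one F5.
- This gives (E)-1-[4-(benzyloxy)-2-hydroxy-6-methoxyphenyl]-3-[4-(benzyloxy)-3-bromophenyl]prop-2-en-1-one F6.
- Miyaura borylation (B2pin2, PdCl2(dppf), KOAc, dioxane, 90 °C) gives (E)-1-[4-(benzyloxy)-2-hydroxy-6-methoxyphenyl]-3-[4-(benzyloxy)-3-(4,4,5,5-tetramethyl-1,3,2-dioxaborolan-2-yl)phenyl]prop-2-en-1-one F7.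
- Suzuki coupling of F7 with 11 under the step 9 conditions gives 20.
- The chalcone has no stereocentre, so the coupling base does no harm, and any material that closes to 21 is the next intermediate anyway.

**Step 14 (kinetic resolution of a large, electron-rich 5-methoxy ketone).** Reduction may be too slow or not selective enough, or the flavone may be attacked.
- The fallback replaces the catalytic resolution by a physical one. It sets out from 21 and comes back at 22.
- Preparative HPLC or SFC on an immobilised amylose tris(3,5-dimethylphenylcarbamate) phase separates 22 from the (2R)-penta-O-benzyl flavanone–flavone F8.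
- F8 is re-equilibrated through chalcone 20 (NaOAc, EtOH/THF, reflux) to 21 and recycled.
- In either case the 2S assignment is confirmed by CD: negative band near 290 nm and positive band near 330 nm.

## Further compounds
F1 | step 9 | 2-[4-(benzyloxy)-3-bromophenyl]-1,3-dioxolane | Brc1cc(C2OCCO2)ccc1OCc1ccccc1
F2 | step 9 | [2-(benzyloxy)-5-(1,3-dioxolan-2-yl)phenyl]lithium | [Li]c1cc(C2OCCO2)ccc1OCc1ccccc1
F3 | step 9 | [2-(benzyloxy)-5-(1,3-dioxolan-2-yl)phenyl]zinc chloride | Cl[Zn]c1cc(C2OCCO2)ccc1OCc1ccccc1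
F4 | step 9 | 5,7-bis(benzyloxy)-6-[2-(benzyloxy)-5-(1,3-dioxolan-2-yl)phenyl]-2-[4-(benzyloxy)phenyl]-4H-chromen-4-one | O=c1cc(-c2ccc(OCc3ccccc3)cc2)oc2cc(OCc3ccccc3)c(-c3cc(C4OCCO4)ccc3OCc3ccccc3)c(OCc3ccccc3)c12
F5 | step 12 | 1-[4-(benzyloxy)-2-hydroxy-6-methoxyphenyl]-3-[4-(benzyloxy)-3-bromophenyl]-3-hydroxypropan-1-one | COc1cc(OCc2ccccc2)cc(O)c1C(=O)CC(O)c1ccc(OCc2ccccc2)c(Br)c1
F6 | step 12 | (E)-1-[4-(benzyloxy)-2-hydroxy-6-methoxyphenyl]-3-[4-(benzyloxy)-3-bromophenyl]prop-2-en-1-one | COc1cc(OCc2ccccc2)cc(O)c1C(=O)/C=C/c1ccc(OCc2ccccc2)c(Br)c1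
F7 | step 12 | (E)-1-[4-(benzyloxy)-2-hydroxy-6-methoxyphenyl]-3-[4-(benzyloxy)-3-(4,4,5,5-tetramethyl-1,3,2-dioxaborolan-2-yl)phenyl]prop-2-en-1-one | COc1cc(OCc2ccccc2)cc(O)c1C(=O)/C=C/c1ccc(OCc2ccccc2)c(B2OC(C)(C)C(C)(C)O2)c1
F8 | step 14 | (2R)-penta-O-benzyl flavanone–flavone | COc1cc(OCc2ccccc2)cc2c1C(=O)C[C@H](c1ccc(OCc3ccccc3)c(-c3c(OCc4ccccc4)cc4oc(-c5ccc(OCc6ccccc6)cc5)cc(=O)c4c3OCc3ccccc3)c1)O2
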